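The target is a cis-fused bicycle: a γ-lactone ring C9'(=O)–O–C7–C8–C8' (C7 bears the trihydroxyphenyl group) and a tetrahydrofuran ring C8–C9–O–C7'–C8' (C7' bears the catechol). The key step exploits the chain C9–C8–C8'–C9', which is the carbon frame of a butenolide whose two central carbons each carry one aryl carbinol carbon on opposite ring faces. In one operation a lithiated aryl dithiane (C7) adds to C8 of (5R)-5-menthyloxy-2(5H)-furanone and the enolate adds through C8' to an aryl aldehyde (C7'), so the acetal centre C9 alone sets C8 and C8'. Later, hydride reduction at C7 turns the lactone over onto O7 and a cationic closure at C7' builds the ether ring. All phenols travel as benzyl ethers.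

Key step: step 4

Atom labels: C9' lactone carbonyl, C7 lactone carbinol carbon, C8 and C8' ring-fusion carbons (C8' next to C9'), C9 ether CH2, C7' ether carbon. The target is (7S,8R,7'S,8'S).

Remark on the chemistry: the aldol forms C7' as both epimers. The mixture is assumed to be carried through steps 5 to 7 without separation, because step 8 sends both epimers through one benzylic cation. The (5R) acetal epimer of the l-menthyl butenolide is the one that leads to the target enantiomer, and no building block needed correction.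

Step 1
Reactants: 1 3,4,5-tris(benzyloxy)benzaldehyde
Product: 2 2-[3,4,5-tris(benzyloxy)phenyl]-1,3-dithiane
Conditions: HS(CH2)3SH, BF3·OEt2 (cat.), CH2Cl2, 0 °C → rt
Reagents that add atoms: propane-1,3-dithiol, SCCCS
Why: BF3-catalysed dithioacetalisation of an aromatic aldehyde (thioacetal formation) is reliable, leaves the benzyl ethers alone and creates no stereocentre.

Step 2
Reactants: 3 furfural
Product: 5 5-hydroxy-2(5H)-furanone (racemic), via furfural endoperoxide 4 (not isolated)
Conditions: O2, visible light, methylene blue (3,7-bis(dimethylamino)phenothiazin-5-ium chloride, cat.), MeOH, rt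
Reagents that add atoms: dioxygen, O=O
Why: Dye-sensitised photo-oxygenation: singlet oxygen adds to the furan in a [4+2] cycloaddition to give endoperoxide 4, which methanol fragments at the formyl group, expelling methyl formate and leaving the racemic hydroxybutenolide 5.

Step 3
Reactants: 5 5-hydroxy-2(5H)-furanone; 6 (−)-menthol
Product: 8 (5R)-5-(l-menthyloxy)-2(5H)-furanone, via (5S)-epimer acetal 7 (not isolated)
Conditions: (+)-camphor-10-sulfonic acid (CSA, cat.), toluene, reflux, Dean–Stark; crystallisation from petroleum ether; liquor re-equilibrated with CSA and crystallised again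
Reagents that add atoms: none
Why: Acid-catalysed acetal formation at the lactol carbon gives both C5 epimers, which interconvert through the ring oxocarbenium ion, so crystallising the less soluble (5R) acetal 8 and re-equilibrating the liquor rich in 7 under the same acid should deliver a single diastereomer (crystallisation-driven resolution of the acetal centre).

Step 4
Reactants: 2 2-[3,4,5-tris(benzyloxy)phenyl]-1,3-dithiane; 8 (5R)-5-(l-menthyloxy)-2(5H)-furanone; 9 3,4-bis(benzyloxy)benzaldehyde
Product: 13 (3S,4R,5R)-3-{[3,4-bis(benzyloxy)phenyl](hydroxy)methyl}-5-(l-menthyloxy)-4-{2-[3,4,5-tris(benzyloxy)phenyl]-1,3-dithian-2-yl}dihydrofuran-2(3H)-one (both C7' epimers), via 2-lithio dithiane 10 (not isolated), via lithium lactone enolate 11 (not isolated), via lithium aldolate 12 (not isolated)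
Conditions: n-BuLi, THF, −78 → −30 °C; then 8, −78 °C; then 9, −78 °C; NH4Cl (aq) at −78 °C
Reagents that add atoms: none
Why: n-BuLi removes the C2 proton of 2 and the soft, sulfur- and aryl-stabilised carbanion 10 adds in a Michael addition to C4 of butenolide 8 (C8), after which the lactone enolate 11 attacks aldehyde 9 through C3 (C8') in an aldol addition and the aldolate 12 is protonated cold. The closest known reaction type is the tandem conjugate addition and aldol trapping of lithiated 2-aryl-1,3-dithianes on 5-alkoxy-2(5H)-furanones. No ring is closed: two C–C bonds (C7–C8 and C8'–C7') and three stereocentres are formed. C8 is set by the acetal centre C9, whose menthyloxy group blocks one face of the flat ring so that 10 enters anti to it; C8' is set by the new bulky dithianyl group at C8, the aldehyde approaching the enolate from the opposite face (trans); C7' is not controlled and both epimers are carried on because the later cationic closure converges them. The step needs 1,4- over 1,2-addition, which the delocalised dithianyl anion and the unhindered β-carbon of the ring-locked butenolide should secure, and it needs C–C bond formation to outrun proton transfer and retro-aldol, which the non-enolisable aldehyde and the quench at −78 °C should secure.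

Step 5
Reactants: 13 aldol adduct (both C7' epimers)
Product: 14 (3S,4R,5R)-3-{[3,4-bis(benzyloxy)phenyl](hydroxy)methyl}-5-(l-menthyloxy)-4-[3,4,5-tris(benzyloxy)benzoyl]dihydrofuran-2(3H)-one (both C7' epimers)
Conditions: HgO, BF3·OEt2, THF/H2O (85:15), rt
Reagents that add atoms: water, O
Why: Mercury-assisted hydrolysis of the dithioacetal (thiophilic Lewis acid, water as the oxygen source) should unmask the C7 aryl ketone without touching the acetal, the lactone, the benzyl ethers or the existing stereocentres, and the trans disposition of the aroyl and carbinol arms prevents hemiketal formation.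

Step 6
Reactants: 14 C7 ketone (both C7' epimers)
Product: 17 (3S,3aS,6aS)-6-[3,4-bis(benzyloxy)phenyl]-4-hydroxy-3-[3,4,5-tris(benzyloxy)phenyl]tetrahydro-1H,3H-furo[3,4-c]furan-1-one (lactol; anomers at C9 and both C7' epimers), via (7S) lithium alkoxide 15 (not isolated), via hydroxy aldehyde lactone 16 (not isolated)
Conditions: LiBH(s-Bu)3 (1.2 equiv), THF, −78 → 0 °C; NH4Cl (aq)
Reagents that add atoms: none
Why: Felkin–Anh-controlled ketone reduction by a bulky borohydride: hydride should attack the Re face of C7 anti to C8', the ring carbon carrying the branched carbinol arm (lithium chelation to the C9 oxygens points the same way), giving the (7S) alkoxide 15, which translactonises onto C9' through a bicyclic ortho-ester-type intermediate (2,6-dioxabicyclo[2.2.1]heptane); the freed C9 hemiacetal oxide expels menthoxide irreversibly and the aldehyde 16 is held as lactol 17 by the now cis C7' hydroxyl.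

Step 7
Reactants: 17 lactol
Product: 18 (3S,4R,5S)-3-{[3,4-bis(benzyloxy)phenyl](hydroxy)methyl}-4-(hydroxymethyl)-5-[3,4,5-tris(benzyloxy)phenyl]dihydrofuran-2(3H)-one (both C7' epimers)
Conditions: NaBH4, THF/MeOH, −20 → 0 °C; pH 7 phosphate buffer
Reagents that add atoms: none
Why: Borohydride reduction of a lactol through its open hydroxy aldehyde form should give the primary C9 alcohol while the γ-lactone survives at or below 0 °C; no stereocentre is touched, and a drift of the lactone back to O9 would have to pass the strained bicyclic ortho-ester without a lithium alkoxide to drive it.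

Step 8
Reactants: 18 diol lactone (both C7' epimers)
Product: 19 (3S,3aR,6S,6aS)-6-[3,4-bis(benzyloxy)phenyl]-3-[3,4,5-tris(benzyloxy)phenyl]tetrahydro-1H,3H-furo[3,4-c]furan-1-one
Conditions: CSA (0.2 equiv), CH2Cl2, 4 Å molecular sieves, 0 °C → rt
Reagents that add atoms: none
Why: Acid-catalysed SN1 etherification: both C7' epimers ionise to the same 4-benzyloxy-stabilised benzylic cation, which the cis C9 hydroxyl captures in a 5-exo closure to give the cis-fused tetrahydrofuran with the aryl group on the convex face, trans to C9' across C7'–C8', the (7'S) configuration favoured kinetically and thermodynamically.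

Step 9
Reactants: 19 pentabenzyl ether of the target
Product: 20 (3S,3aR,6S,6aS)-6-(3,4-dihydroxyphenyl)-3-(3,4,5-trihydroxyphenyl)tetrahydro-1H,3H-furo[3,4-c]furan-1-one (target)
Conditions: H2 (1 atm), 10% Pd/C, THF/EtOAc, rt, stopped after uptake for five benzyl groups
Reagents that add atoms: none
Why: Catalytic hydrogenolysis of aryl benzyl ethers over Pd/C in a neutral aprotic solvent is faster than cleavage of the ring benzylic C–O bonds at C7 and C7', so stopping at the uptake for five benzyl groups should free the pentaphenol with all four stereocentres unchanged.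

Compound list
1 | 3,4,5-tris(benzyloxy)benzaldehyde | O=Cc1cc(OCc2ccccc2)c(OCc2ccccc2)c(OCc2ccccc2)c1 | starting material
2 | 2-[3,4,5-tris(benzyloxy)phenyl]-1,3-dithiane | C1CSC(SC1)c1cc(OCc2ccccc2)c(OCc2ccccc2)c(OCc2ccccc2)c1 | intermediate
3 | furfural (furan-2-carbaldehyde) | O=Cc1ccco1 | starting material
4 | furfural 2,5-endoperoxide, 2,3,7-trioxabicyclo[2.2.1]hept-5-ene-1-carbaldehyde (racemic, not isolated) | O=CC12C=CC(O1)OO2 | intermediate
5 | 5-hydroxy-2(5H)-furanone (racemic) | OC1OC(=O)C=C1 | intermediate
6 | (−)-menthol, (1R,2S,5R)-2-isopropyl-5-methylcyclohexanol | C[C@@H]1CC[C@H]([C@@H](C1)O)C(C)C | starting material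
7 | (5S)-5-[(1R,2S,5R)-menthyloxy]-2(5H)-furanone (stays in the liquor, re-equilibrated, not isolated) | C[C@@H]1CC[C@H]([C@@H](C1)O[C@H]2OC(=O)C=C2)C(C)C | intermediate
8 | (5R)-5-[(1R,2S,5R)-menthyloxy]-2(5H)-furanone | C[C@@H]1CC[C@H]([C@@H](C1)O[C@@H]2OC(=O)C=C2)C(C)C | intermediate
9 | 3,4-bis(benzyloxy)benzaldehyde | O=Cc1ccc(OCc2ccccc2)c(OCc2ccccc2)c1 | starting material
10 | 2-lithio-2-[3,4,5-tris(benzyloxy)phenyl]-1,3-dithiane (not isolated) | [Li]C1(SCCCS1)c1cc(OCc2ccccc2)c(OCc2ccccc2)c(OCc2ccccc2)c1 | intermediate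
11 | lithium enolate of (4R,5R)-5-(l-menthyloxy)-4-{2-[3,4,5-tris(benzyloxy)phenyl]-1,3-dithian-2-yl}dihydrofuran-2(3H)-one (not isolated) | C[C@@H]1CC[C@H]([C@@H](C1)O[C@@H]2OC(O[Li])=C[C@H]2C2(SCCCS2)c2cc(OCc3ccccc3)c(OCc3ccccc3)c(OCc3ccccc3)c2)C(C)C | intermediate
12 | lithium aldolate (C7' lithium alkoxide) of 13, both C7' epimers (not isolated) | C[C@@H]1CC[C@H]([C@@H](C1)O[C@@H]2OC(=O)[C@H](C(O[Li])c3ccc(OCc4ccccc4)c(OCc4ccccc4)c3)[C@H]2C2(c3cc(OCc4ccccc4)c(OCc4ccccc4)c(OCc4ccccc4)c3)SCCCS2)C(C)C | intermediate
13 | (3S,4R,5R)-3-{[3,4-bis(benzyloxy)phenyl](hydroxy)methyl}-5-(l-menthyloxy)-4-{2-[3,4,5-tris(benzyloxy)phenyl]-1,3-dithian-2-yl}dihydrofuran-2(3H)-one; carbinol carbon C7' as both epimers; ring substituents trans,trans | C[C@@H]1CC[C@H]([C@@H](C1)O[C@@H]2OC(=O)[C@H](C(O)c3ccc(OCc4ccccc4)c(OCc4ccccc4)c3)[C@H]2C2(c3cc(OCc4ccccc4)c(OCc4ccccc4)c(OCc4ccccc4)c3)SCCCS2)C(C)C | intermediate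
14 | (3S,4R,5R)-3-{[3,4-bis(benzyloxy)phenyl](hydroxy)methyl}-5-(l-menthyloxy)-4-[3,4,5-tris(benzyloxy)benzoyl]dihydrofuran-2(3H)-one; C7' both epimers | C[C@@H]1CC[C@H]([C@@H](C1)O[C@@H]2OC(=O)[C@H](C(O)c3ccc(OCc4ccccc4)c(OCc4ccccc4)c3)[C@H]2C(=O)c2cc(OCc3ccccc3)c(OCc3ccccc3)c(OCc3ccccc3)c2)C(C)C | intermediate
15 | lithium (7S)-alkoxide of (3S,4S,5R)-3-{[3,4-bis(benzyloxy)phenyl](hydroxy)methyl}-4-{(S)-hydroxy[3,4,5-tris(benzyloxy)phenyl]methyl}-5-(l-menthyloxy)dihydrofuran-2(3H)-one (not isolated) | C[C@@H]1CC[C@H]([C@@H](C1)O[C@@H]2OC(=O)[C@H](C(O)c3ccc(OCc4ccccc4)c(OCc4ccccc4)c3)[C@H]2[C@H](O[Li])c2cc(OCc3ccccc3)c(OCc3ccccc3)c(OCc3ccccc3)c2)C(C)C | intermediate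
16 | (2S,3S,4S)-4-{[3,4-bis(benzyloxy)phenyl](hydroxy)methyl}-5-oxo-2-[3,4,5-tris(benzyloxy)phenyl]tetrahydrofuran-3-carbaldehyde; C7' both epimers (not isolated) | O=C1O[C@H](c2cc(OCc3ccccc3)c(OCc3ccccc3)c(OCc3ccccc3)c2)[C@@H](C=O)[C@H]1C(O)c1ccc(OCc2ccccc2)c(OCc2ccccc2)c1 | intermediate
17 | (3S,3aS,6aS)-6-[3,4-bis(benzyloxy)phenyl]-4-hydroxy-3-[3,4,5-tris(benzyloxy)phenyl]tetrahydro-1H,3H-furo[3,4-c]furan-1-one; lactol, C4 (C9) anomers and C6 (C7') epimers | O=C1O[C@H](c2cc(OCc3ccccc3)c(OCc3ccccc3)c(OCc3ccccc3)c2)[C@H]2C(O)OC(c3ccc(OCc4ccccc4)c(OCc4ccccc4)c3)[C@@H]12 | intermediate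
18 | (3S,4R,5S)-3-{[3,4-bis(benzyloxy)phenyl](hydroxy)methyl}-4-(hydroxymethyl)-5-[3,4,5-tris(benzyloxy)phenyl]dihydrofuran-2(3H)-one; C7' both epimers | O=C1O[C@H](c2cc(OCc3ccccc3)c(OCc3ccccc3)c(OCc3ccccc3)c2)[C@@H](CO)[C@H]1C(O)c1ccc(OCc2ccccc2)c(OCc2ccccc2)c1 | intermediate
19 | (3S,3aR,6S,6aS)-6-[3,4-bis(benzyloxy)phenyl]-3-[3,4,5-tris(benzyloxy)phenyl]tetrahydro-1H,3H-furo[3,4-c]furan-1-one | O=C1O[C@H](c2cc(OCc3ccccc3)c(OCc3ccccc3)c(OCc3ccccc3)c2)[C@H]2CO[C@H](c3ccc(OCc4ccccc4)c(OCc4ccccc4)c3)[C@@H]12 | intermediate
20 | (3S,3aR,6S,6aS)-6-(3,4-dihydroxyphenyl)-3-(3,4,5-trihydroxyphenyl)tetrahydro-1H,3H-furo[3,4-c]furan-1-one | O=C1O[C@H](c2cc(O)c(O)c(O)c2)[C@H]2CO[C@H](c3ccc(O)c(O)c3)[C@@H]12 | target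

Total step count: 9.
Longest linear sequence: 8 steps (furfural 3 → 20 through steps 2, 3, 4, 5, 6, 7, 8, 9); the dithiane branch from 1 is 7 steps.

Steps most likely to fail

1. Step 6. Hydride may be delivered to the wrong face of the C7 ketone under substrate control, which after lactone turnover would place the trihydroxyphenyl-bearing carbon in the endo series. The C7' aldolate may also revert by retro-aldol while the mixture warms. Fallback: setting out from 14, a reagent-controlled Corey–Bakshi–Shibata reduction is used. The reagents are BH3·SMe2 in excess and 2-methyl-CBS-oxazaborolidine [1-methyl-3,3-diphenyltetrahydro-1H,3H-pyrrolo[1,2-c][1,3,2]oxazaborole], as the enantiomer that leads to the (7S) series, in THF at −20 °C. With the aryl group as the large substituent, the chosen enantiomer sends hydride to the Re face. Under these non-basic conditions the lactone does not turn over, and the product is the (7S)-hydroxy menthyloxy lactone F1. The lactone is then turned over in a separate operation with LiN(SiMe3)2 in THF (−78 → 0 °C), through alkoxide 15 with loss of menthol, and the route is rejoined at lactol 17.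

2. Step 9. Hydrogenolysis may run on past the benzyl ethers and cleave the benzylic lactone C7–O or ether C7'–O bond once the para phenols are free, or the removal of five benzyl groups may stall. Fallback: setting out from 19, a non-reductive Lewis acid debenzylation is used: BCl3 with pentamethylbenzene as benzyl cation scavenger in CH2Cl2 at −78 °C, quenched cold with MeOH. This returns directly to 20 without a new intermediate.

3. Step 4. The lithium aldolate may revert (retro-aldol), or the enolate may be protonated before the aldehyde is consumed, leaving only the conjugate adduct. Fallback: setting out from 2 and 8, the two bond formations are separated. The conjugate addition alone (n-BuLi, THF, −78 °C) is quenched cold to isolate the trans Michael adduct F2. Its enolate is regenerated with LiN(i-Pr)2 at −78 °C and transmetallated with ZnCl2, and 9 is then added. The zinc aldolate resists retro-aldol, and the route is rejoined at 13.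

Further compounds
F1 | step 6 | (3S,4S,5R)-3-{[3,4-bis(benzyloxy)phenyl](hydroxy)methyl}-4-{(S)-hydroxy[3,4,5-tris(benzyloxy)phenyl]methyl}-5-(l-menthyloxy)dihydrofuran-2(3H)-one (C7' both epimers) | C[C@@H]1CC[C@H]([C@@H](C1)O[C@@H]2OC(=O)[C@H](C(O)c3ccc(OCc4ccccc4)c(OCc4ccccc4)c3)[C@H]2[C@H](O)c2cc(OCc3ccccc3)c(OCc3ccccc3)c(OCc3ccccc3)c2)C(C)C
F0 | step 9 | none | none
F2 | step 4 | (4R,5R)-5-(l-menthyloxy)-4-{2-[3,4,5-tris(benzyloxy)phenyl]-1,3-dithian-2-yl}dihydrofuran-2(3H)-one | C[C@@H]1CC[C@H]([C@@H](C1)O[C@@H]2OC(=O)C[C@H]2C2(c3cc(OCc4ccccc4)c(OCc4ccccc4)c(OCc4ccccc4)c3)SCCCS2)C(C)C
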